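The target is disconnected at the two C–CH3 bonds on the adjacent quaternary cyclobutane carbons C1 and C2. Without them the ring is the cis,trans,cis tetracarboxylate of a commercial dianhydride. C1 and C2 are made the fusion atoms between the cyclobutane and a five-membered N-(4-methoxybenzyl) imide ring, while the C3 and C4 carboxyls stay free. In one operation, sequential enolisation and methylation at both fusion carbons sets both quaternary stereocentres with retention, because the four/five ring fusion can only be cis and the C3/C4 carboxylates cannot enolise. The imide carbonyls later become C6 of the two 4-methoxy-3-methyl-2-pyranones through a dialdehyde.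

Key step: step 2

Remark: the target and all symmetric intermediates are meso; 3, 7 and 10 are racemic and drawn as one enantiomer; 16 and 17 are mixtures at the side-chain centres, which vanish in step 9; in the bicyclic imides the quaternary carbons are C1/C5 and the CH–CO2H carbons C6/C7 of the 3-azabicyclo[3.2.0]heptane.

Step 1
Reactants: 1 cis,trans,cis-cyclobutane-1,2,3,4-tetracarboxylic dianhydride; 2 4-methoxybenzylamine
Product: 5 N-(4-methoxybenzyl) cis,trans,cis-cyclobutane-1,2,3,4-tetracarboxylic 1,2-imide 3,4-diacid, via amic acid anhydride 3 (not isolated), via imide anhydride 4 (not isolated)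
Conditions: 1 (2 equiv), DMF, 0 °C, slow addition of 2 (1 equiv), rt; Ac2O, NaOAc, 80 °C; then H2O, 60 °C; acid–base extraction
Reagents that add atoms: 4-methoxybenzylamine (COc1ccc(CN)cc1); water (O)
Why: Anhydride aminolysis, acetic-anhydride-mediated imidisation of the amic acid and hydrolysis of the second anhydride are standard acyl substitutions; excess dianhydride keeps bis-imide formation down (the bis-imide is neutral and is removed by base extraction), and no stereocentre can change because each five-membered ring can only be cis-fused to the cyclobutane.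

Step 2
Reactants: 5 N-(4-methoxybenzyl) imide diacid; 6 iodomethane
Product: 8 3-(4-methoxybenzyl)-1,5-dimethyl-2,4-dioxo-3-azabicyclo[3.2.0]heptane-6,7-dicarboxylic acid (methyls cis to the CO2H groups), via monomethyl imide diacid 7 (not isolated)
Conditions: LiN(iPr)2 (3.3 equiv), THF/DMPU, −78 °C; MeI (1.2 equiv), −78 to −40 °C; LiN(iPr)2 (1.5 equiv), −78 °C; MeI (2 equiv), −78 to −20 °C; aqueous HCl
Reagents that add atoms: iodomethane (CI)
Why: Two equivalents of LiN(iPr)2 turn the C6/C7 carboxylic acids into lithium carboxylates and the third removes the C1–H next to an imide carbonyl, giving a ring-fusion lithium enolate that attacks iodomethane in an SN2 reaction; the second charge of base and iodomethane repeats this at C5. The closest known reaction type is C-alkylation of ring-fusion enolates of bicyclic succinimides and of cyclobutane-fused lactones. No ring is closed. Each new quaternary stereocentre (C1 and C5) is fixed by the ring fusion itself: a five-membered imide can only be cis-fused to the cyclobutane, so the methyl must take the place of the hydrogen (retention), on the face away from the imide ring. The selectivity needed is imide α-CH over carboxylate α-CH and C- over O-methylation; the negative charge of each carboxylate makes C6–H and C7–H far less acidic than the imide α-hydrogens, and lithium carboxylates are poor nucleophiles at low temperature, so the cis,trans,cis array bought with 1 should be carried through intact.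

Step 3
Reactants: 8 dimethylated imide diacid
Product: 9 di-tert-butyl 3-(4-methoxybenzyl)-1,5-dimethyl-2,4-dioxo-3-azabicyclo[3.2.0]heptane-6,7-dicarboxylate
Conditions: Cl3CC(=NH)OtBu (5 equiv), CH2Cl2/cyclohexane, rt (BF3·OEt2 cat. if slow)
Reagents that add atoms: tert-butyl 2,2,2-trichloroacetimidate (CC(C)(C)OC(=N)C(Cl)(Cl)Cl)
Why: O-alkylative esterification by tert-butyl cation transfer from the protonated imidate never activates the carboxyl carbons, so the cis-diacid cannot close to an anhydride and C6/C7 cannot epimerise.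

Step 4
Reactants: 9 N-(4-methoxybenzyl) imide di-tert-butyl ester
Product: 12 cis,trans,cis-3,4-bis(tert-butoxycarbonyl)-1,2-dimethylcyclobutane-1,2-dicarboxylic acid, via amic acid 10 (not isolated), via cyclic anhydride 11 (not isolated)
Conditions: LiOH, THF/H2O, rt; then aqueous HCl to pH 3, 45 °C; cold EtOAc extraction
Reagents that add atoms: lithium hydroxide ([Li+].[OH-]); water (O)
Why: Alkaline imide hydrolysis gives the amic acid, whose secondary amide is then cleaved at pH 3 by the cis-neighbouring carboxyl through the cyclic anhydride (intramolecular carboxyl-assisted amide hydrolysis, strongly accelerated by the two quaternary carbons), the amine leaving as its ammonium salt while the tert-butyl esters survive the weakly acidic medium.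

Step 5
Reactants: 12 hindered diacid di-tert-butyl ester
Product: 13 di-tert-butyl 3,4-bis(hydroxymethyl)-3,4-dimethylcyclobutane-1,2-dicarboxylate (CH2OH groups cis to each other, trans to the esters)
Conditions: BH3·THF (5 equiv), THF, 0 °C to rt; MeOH
Reagents that add atoms: none
Why: Borane reduction of carboxylic acids proceeds through acyloxyboranes far faster than reduction of esters, so both hindered acids should be reduced to primary alcohols while the tert-butyl esters remain.

Step 6
Reactants: 13 diol
Product: 14 di-tert-butyl 3,4-diformyl-3,4-dimethylcyclobutane-1,2-dicarboxylate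
Conditions: (COCl)2, DMSO, CH2Cl2, −78 °C; Et3N, −78 to 0 °C; used crude
Reagents that add atoms: none
Why: Swern oxidation converts both hydroxyls into alkoxysulfonium salts before base is added, so no free hydroxyl is left to form a lactol and be over-oxidised to a lactone, and the aldehydes, having no α-hydrogen, can neither epimerise nor self-condense.

Step 7
Reactants: 14 dialdehyde; 15 methyl 2-methylacetoacetate
Product: 16 di-tert-butyl 3,4-bis(1-hydroxy-5-methoxy-4-methyl-3,5-dioxopentyl)-3,4-dimethylcyclobutane-1,2-dicarboxylate (diastereomer mixture)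
Conditions: 15 (3.5 equiv), LiN(iPr)2 (7 equiv), THF, 0 °C; then 14, −78 to −30 °C; AcOH
Reagents that add atoms: methyl 2-methylacetoacetate (CC(=O)C(C)C(=O)OC)
Why: Aldol addition of the γ-carbon of the β-keto ester dianion to the two non-enolisable aldehydes; the lactolate formed from the first alkoxide and the neighbouring aldehyde is in equilibrium with the open aldehyde and is drained by excess dianion, and the new carbinol and C2 centres need no control because steps 8 and 9 erase them.

Step 8
Reactants: 16 bis(δ-hydroxy β-keto ester)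
Product: 17 di-tert-butyl 3,4-bis(5-methoxy-4-methyl-3,5-dioxopentanoyl)-3,4-dimethylcyclobutane-1,2-dicarboxylate
Conditions: Dess–Martin periodinane (3 equiv), NaHCO3, CH2Cl2, 0 °C to rt
Reagents that add atoms: none
Why: Dess–Martin oxidation of both secondary alcohols under bicarbonate buffering should give the bis(β,δ-diketo ester) without acid that could dehydrate hemiketal forms, and the ring stereocentres are not involved.

Step 9
Reactants: 17 bis(β,δ-diketo ester)
Product: 18 di-tert-butyl 3,4-bis(4-hydroxy-3-methyl-2-oxo-2H-pyran-6-yl)-3,4-dimethylcyclobutane-1,2-dicarboxylate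
Conditions: DBU (4 equiv), toluene, rt to 60 °C; aqueous HCl
Reagents that add atoms: none
Why: Base-mediated enol lactonisation of each 3,5-dioxo ester (the C5 enolate oxygen attacks the methyl ester in a 6-exo-trig acyl substitution with loss of methanol) is the standard entry to 6-substituted 4-hydroxy-3-methyl-2-pyranones, the stabilised pyranone anion is the thermodynamic outlet, and DBU is far too weak to enolise the tert-butyl esters.

Step 10
Reactants: 18 bis(4-hydroxy-2-pyranone)
Product: 19 di-tert-butyl 3,4-bis(4-methoxy-3-methyl-2-oxo-2H-pyran-6-yl)-3,4-dimethylcyclobutane-1,2-dicarboxylate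
Conditions: Me2SO4 (3 equiv), K2CO3, acetone, 50 °C
Reagents that add atoms: dimethyl sulfate (COS(=O)(=O)OC)
Why: O-alkylation of the ambident 4-hydroxy-2-pyranone anion with Me2SO4/K2CO3 in acetone should favour the 4-methoxy-2-pyranone over the isomeric 2-methoxy-4-pyranone, as is usual for 5-unsubstituted 4-hydroxy-2-pyranones.

Step 11
Reactants: 19 bis(4-methoxy-2-pyranone) di-tert-butyl ester
Product: 20 3,4-bis(4-methoxy-3-methyl-2-oxo-2H-pyran-6-yl)-3,4-dimethylcyclobutane-1,2-dicarboxylic acid (CNP0574758.1)
Conditions: CF3CO2H/CH2Cl2, rt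
Reagents that add atoms: none
Why: Acidolysis of the tert-butyl esters (loss of the tert-butyl cation as isobutene) frees both acids under conditions to which the methoxypyranones and the all-carbon ring stereocentres are inert, so the cis,trans,cis array from steps 1 and 2 is delivered unchanged.

Compound list
1 | cis,trans,cis-cyclobutane-1,2,3,4-tetracarboxylic dianhydride (anhydride rings on opposite faces) | O=C1[C@H]2[C@H](C3=O)[C@H](C(=O)O3)[C@H]2C(=O)O1 | starting material
2 | 4-methoxybenzylamine | COc1ccc(CN)cc1 | starting material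
3 | amic acid anhydride (one anhydride opened to cis CONH-PMB/CO2H, racemic) | O=C(NCc1ccc(OC)cc1)[C@H]2[C@H](C3=O)[C@H](C(=O)O3)[C@H]2C(=O)O | intermediate (not isolated)
4 | imide anhydride (N-PMB imide on one face, anhydride on the other) | O=C1[C@H]2[C@H](C3=O)[C@H](C(=O)O3)[C@H]2C(=O)N1Cc1ccc(OC)cc1 | intermediate (not isolated)
5 | N-(4-methoxybenzyl) cis,trans,cis-cyclobutane-1,2,3,4-tetracarboxylic 1,2-imide 3,4-diacid (imide ring trans to both CO2H) | O=C1[C@H]2[C@H](C(=O)O)[C@H](C(=O)O)[C@H]2C(=O)N1Cc1ccc(OC)cc1 | intermediate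
6 | iodomethane | CI | starting material
7 | 1-methyl derivative of 5 (methyl cis to the CO2H groups, racemic) | O=C1[C@@]2(C)[C@H](C(=O)O)[C@H](C(=O)O)[C@H]2C(=O)N1Cc1ccc(OC)cc1 | intermediate (not isolated)
8 | 3-(4-methoxybenzyl)-1,5-dimethyl-2,4-dioxo-3-azabicyclo[3.2.0]heptane-6,7-dicarboxylic acid (both methyls cis to the CO2H groups) | O=C1[C@@]2(C)[C@H](C(=O)O)[C@H](C(=O)O)[C@@]2(C)C(=O)N1Cc1ccc(OC)cc1 | intermediate
9 | di-tert-butyl ester of 8 | O=C1[C@@]2(C)[C@H](C(=O)OC(C)(C)C)[C@H](C(=O)OC(C)(C)C)[C@@]2(C)C(=O)N1Cc1ccc(OC)cc1 | intermediate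
10 | amic acid from 9 (cis CONH-PMB and CO2H on the methylated carbons, racemic) | O=C(NCc1ccc(OC)cc1)[C@@]2(C)[C@H](C(=O)OC(C)(C)C)[C@H](C(=O)OC(C)(C)C)[C@@]2(C)C(=O)O | intermediate (not isolated)
11 | cyclic anhydride of 12 | O=C1[C@@]2(C)[C@H](C(=O)OC(C)(C)C)[C@H](C(=O)OC(C)(C)C)[C@@]2(C)C(=O)O1 | intermediate (not isolated)
12 | cis,trans,cis-3,4-bis(tert-butoxycarbonyl)-1,2-dimethylcyclobutane-1,2-dicarboxylic acid | OC(=O)[C@@]1(C)[C@H](C(=O)OC(C)(C)C)[C@H](C(=O)OC(C)(C)C)[C@@]1(C)C(=O)O | intermediate
13 | di-tert-butyl 3,4-bis(hydroxymethyl)-3,4-dimethylcyclobutane-1,2-dicarboxylate | OC[C@@]1(C)[C@H](C(=O)OC(C)(C)C)[C@H](C(=O)OC(C)(C)C)[C@@]1(C)CO | intermediate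
14 | di-tert-butyl 3,4-diformyl-3,4-dimethylcyclobutane-1,2-dicarboxylate | O=C[C@@]1(C)[C@H](C(=O)OC(C)(C)C)[C@H](C(=O)OC(C)(C)C)[C@@]1(C)C=O | intermediate
15 | methyl 2-methylacetoacetate | CC(=O)C(C)C(=O)OC | starting material
16 | di-tert-butyl 3,4-bis(1-hydroxy-5-methoxy-4-methyl-3,5-dioxopentyl)-3,4-dimethylcyclobutane-1,2-dicarboxylate | COC(=O)C(C)C(=O)CC(O)[C@@]1(C)[C@H](C(=O)OC(C)(C)C)[C@H](C(=O)OC(C)(C)C)[C@@]1(C)C(O)CC(=O)C(C)C(=O)OC | intermediate
17 | di-tert-butyl 3,4-bis(5-methoxy-4-methyl-3,5-dioxopentanoyl)-3,4-dimethylcyclobutane-1,2-dicarboxylate | COC(=O)C(C)C(=O)CC(=O)[C@@]1(C)[C@H](C(=O)OC(C)(C)C)[C@H](C(=O)OC(C)(C)C)[C@@]1(C)C(=O)CC(=O)C(C)C(=O)OC | intermediate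
18 | di-tert-butyl 3,4-bis(4-hydroxy-3-methyl-2-oxo-2H-pyran-6-yl)-3,4-dimethylcyclobutane-1,2-dicarboxylate | Oc1cc([C@@]2(C)[C@H](C(=O)OC(C)(C)C)[C@H](C(=O)OC(C)(C)C)[C@@]2(C)c2cc(O)c(C)c(=O)o2)oc(=O)c1C | intermediate
19 | di-tert-butyl 3,4-bis(4-methoxy-3-methyl-2-oxo-2H-pyran-6-yl)-3,4-dimethylcyclobutane-1,2-dicarboxylate | COc1cc([C@@]2(C)[C@H](C(=O)OC(C)(C)C)[C@H](C(=O)OC(C)(C)C)[C@@]2(C)c2cc(OC)c(C)c(=O)o2)oc(=O)c1C | intermediate
20 | 3,4-bis(4-methoxy-3-methyl-2-oxo-2H-pyran-6-yl)-3,4-dimethylcyclobutane-1,2-dicarboxylic acid (pyranones cis to each other and trans to the CO2H groups) | COc1cc([C@@]2(C)[C@H](C(=O)O)[C@H](C(=O)O)[C@@]2(C)c2cc(OC)c(C)c(=O)o2)oc(=O)c1C | target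

Total step count: 11
Longest linear sequence: 11 steps (1 to 20)

Steps most likely to fail

Step 2. The second deprotonation, next to the newly formed quaternary carbon, may stall; the carboxylates may be O-methylated; or the polyanion may precipitate before it is alkylated. The fallback builds the dimethylated core by a known crossed [2+2] photocycloaddition. It sets out from 2, which is condensed with commercial 2,3-dimethylmaleic anhydride (AcOH, reflux) to N-(4-methoxybenzyl)-2,3-dimethylmaleimide F1. Irradiation of F1 with excess maleic anhydride (300–350 nm, acetone as solvent and triplet sensitiser) should give the cis,anti,cis cycloadduct, the dimethyl imide anhydride F2. Hydrolysis of the anhydride in aqueous THF returns to the route at 8.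

Step 4. Hydroxide attack at the doubly neopentyl imide carbonyls may be slow, or the amic acid may reclose to the imide instead of expelling the amine. The fallback sets out from 9 and removes the nitrogen by activation and reduction. Oxidative debenzylation with (NH4)2Ce(NO3)6 in MeCN/H2O gives the NH imide di-tert-butyl ester F3, and Boc2O/DMAP gives the N-Boc imide F4. NaBH4 in THF/EtOH opens F4 reductively to the hydroxy N-Boc amide F5, which lactonises with loss of tert-butyl carbamate (cat. K2CO3 or gentle warming) to the γ-lactone F6. LiBH4 in THF then reduces F6 to the diol, returning to the route at 13 and bypassing 12.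

Step 8. After the first oxidation the γ-hydroxy ketone may be intercepted as a cyclic hemiketal with the neighbouring side chain, halting the second oxidation. The fallback avoids the ketone stage and sets out from 16. K2CO3 in MeOH lactonises each δ-hydroxy β-keto ester to give the bis(4-hydroxy-3-methyl-5,6-dihydro-2-pyranone) F7. Me2SO4/K2CO3 in acetone then gives the bis(4-methoxy-3-methyl-5,6-dihydro-2-pyranone) F8. Dehydrogenation of both rings with DDQ in dioxane at 80 °C returns to the route at 19, bypassing 17 and 18.

Further compounds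
F1 | step 2 | N-(4-methoxybenzyl)-2,3-dimethylmaleimide | CC1=C(C)C(=O)N(Cc2ccc(OC)cc2)C1=O
F2 | step 2 | dimethyl imide anhydride (cyclic anhydride of 8) | O=C1[C@@]2(C)[C@H](C3=O)[C@H](C(=O)O3)[C@@]2(C)C(=O)N1Cc1ccc(OC)cc1
F3 | step 4 | NH imide di-tert-butyl ester | O=C1[C@@]2(C)[C@H](C(=O)OC(C)(C)C)[C@H](C(=O)OC(C)(C)C)[C@@]2(C)C(=O)N1
F4 | step 4 | N-Boc imide di-tert-butyl ester | O=C1[C@@]2(C)[C@H](C(=O)OC(C)(C)C)[C@H](C(=O)OC(C)(C)C)[C@@]2(C)C(=O)N1C(=O)OC(C)(C)C
F5 | step 4 | hydroxy N-Boc amide (racemic) | OC[C@@]1(C)[C@H](C(=O)OC(C)(C)C)[C@H](C(=O)OC(C)(C)C)[C@@]1(C)C(=O)NC(=O)OC(C)(C)C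
F6 | step 4 | cis-fused γ-lactone di-tert-butyl ester (racemic) | O=C1OC[C@@]2(C)[C@H](C(=O)OC(C)(C)C)[C@H](C(=O)OC(C)(C)C)[C@]21C
F7 | step 8 | bis(4-hydroxy-3-methyl-5,6-dihydro-2-pyranone) di-tert-butyl ester | OC1=C(C)C(=O)OC(C1)[C@@]2(C)[C@H](C(=O)OC(C)(C)C)[C@H](C(=O)OC(C)(C)C)[C@@]2(C)C1CC(O)=C(C)C(=O)O1
F8 | step 8 | bis(4-methoxy-3-methyl-5,6-dihydro-2-pyranone) di-tert-butyl ester | COC1=C(C)C(=O)OC(C1)[C@@]2(C)[C@H](C(=O)OC(C)(C)C)[C@H](C(=O)OC(C)(C)C)[C@@]2(C)C1CC(OC)=C(C)C(=O)O1
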